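All constants were set for the occasion, and the outcome is calculated.

G and Z cannot turn back into anything here, since the scheme has no step out of them.

    Q + D ⇌ Q.D (K1 = 24 M⁻¹, k1 = 81000 M⁻¹ h⁻¹, Ea1 = 66.0 kJ mol⁻¹, ΔH1 = −21.0 kJ mol⁻¹)
    Q + L ⇌ Q.L (K2 = 28 M⁻¹, k2 = 60000 M⁻¹ h⁻¹, Ea2 = 49.0 kJ mol⁻¹, ΔH2 = −8.00 kJ mol⁻¹)
    X + Q.D → Q + G (k3 = 440 M⁻¹ h⁻¹, Ea3 = 46.0 kJ mol⁻¹)
    X + Q.L → Q + Z (k4 = 200 M⁻¹ h⁻¹, Ea4 = 62.0 kJ mol⁻¹)
    D ⇌ L (k5 = 0.016 h⁻¹, Ea5 = 117 kJ mol⁻¹)
    (constants at 90 °C)

| flask | D | X | Q | L | temperature | time | remark |
|---|---|---|---|---|---|---|---|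
| beta | 0.020 M | 2.00 equiv | 0.2 mol% | 0.020 M | 105 °C | 2.0 d |  |
| eta | 0.020 M | 2.00 equiv | 0.2 mol% | 0.020 M |  | 2.0 d | at 120 °C until 15 h, from then on at 90 °C |
| delta | 0.020 M | 2.00 equiv | 0.2 mol% | 0.020 M | 120 °C | 2.0 d |  |
| zeta | 0.020 M | 2.00 equiv | 0.2 mol% | 0.020 M | 90 °C | 2.0 d |  |

1. the flask that comes out highest in excess of G over Z, or "all alike" when all lie within 1.5 percentage points (beta / eta / delta / zeta / all alike)
2. excess of G over Z at the end, beta
3. excess of G over Z at the end, eta
4. excess of G over Z at the end, delta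
5. excess of G over Z at the end, zeta

- Q is single-handed; D and L are mirror images of each other, charged as a racemate, each of them at the stated concentration
- at 90 °C the constants are as listed, elsewhere as the activation energies and enthalpies make them
- an excess is below zero if the other one leads

**What's there.** Each flask holds X at 0.0400 M, D and L at 0.020 M each, and Q at 0.0400 mM. At 90 °C, Q.D returns to Q and D at 3380 h⁻¹, much faster than it goes on at the start, at 17.6 h⁻¹, so treat binding as a pre-equilibrium. D and L exchange there with a time of 31.3 h, shorter than the run of 2.0 d by a factor of 1.54 and no more, so [D] = [L] is a simplification at that temperature, which I keep for a first reckoning.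

**Number to carry.** G then forms over Z in the ratio s, the selectivity factor: the rate constant of the G step times the binding constant of D, over the same pair for Z and L. At 90 °C it is 1.89, and the excess is s less one over s plus one. The effective barrier, activation energy plus binding enthalpy, is 25.0 kJ mol⁻¹ for G and 54.0 kJ mol⁻¹ for Z, a gap of 29.0 kJ mol⁻¹. So s falls to 1.29 at 105 °C and 0.906 at 120 °C. You should find 30.7 % in zeta, 12.6 % in beta and −4.93 % in delta. In zeta D is used faster than L and the exchange makes that up in part, so read zeta's figure as somewhat high.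

**Eta's mixture.** Each turnover takes one X and one of D or L, so with the two pools taken as equal the rate goes with the square of [X]. With the free share of Q held at its starting value, charge over [X] is one plus g times time, and stretches simply add. Here g is 0.00634 h⁻¹ at 90 °C and 0.0192 h⁻¹ at 120 °C. Eta's stretches give 0.288 and 0.209, so expect 66.8 % of X left. The hot stretch makes 67.4 % of the product, which gives 6.70 %. On this reckoning the highest flask is zeta.

**Leave alone.** Keep eta's change at 15 h: an hour at 120 °C turns over 3.03 times as much as one at 90 °C, but at s of 0.906.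

**The forecast.** Its reasoning opens with “Treat the catalyst binding as a fast pre-equilibrium”, and it gave 11.9 % for beta, 6.8 % for eta, −4.8 % for delta and 28.3 % for zeta, with zeta highest.

**The flasks.** They end at 12.0 % in beta, 6.82 % in eta, −4.72 % in delta and 28.2 % in zeta, with zeta highest. In eta, up to 0.625 d, the steps from Q.D and Q.L ran hot and left G at 11.1 % and Z at 12.2 %. From there to 2.00 d they ran cold and brought G to 18.9 % and Z to 16.5 %, gains in a ratio read as 1.81, with s at 1.89. Carried to a flask like zeta kept at 115 °C, s is 1.02, an excess of 0.785 %, and that flask ended at 0.833 %.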